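**Retrosynthetic overview**
- The target is released last by hydrogenolysis of a tetra-O-benzyl ether, so the finished trans-flavanone never sees acid or base.
- The flavanone pyranone ring is closed through its C2–O1 bond: an enantioselective condensation/6-endo oxa-Michael annulation of a 2'-hydroxydeoxybenzoin with 4-(benzyloxy)benzaldehyde sets C2 (S); C3 (R) follows by equilibration to trans.
- The deoxybenzoin comes from palladium-catalysed α-arylation of a phloroacetophenone dibenzyl ether with a 3'-bromoflavone; this CH2–aryl bond becomes the interflavonoid link.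
- The bromoflavone is made first, in one pot, from 2',6'-dihydroxy-4'-methoxyacetophenone and 4-(benzyloxy)-3-bromobenzaldehyde (aldol, C–O ring closure, dehydrogenation).
- Ring order: flavone ring C, then flavanone ring C; all benzene rings are bought.

Assumption: the acetophenone and the three benzyl ethers used as starting materials are catalogue compounds and are bought as such.

**Step 1**
Reactants: 1 (2',6'-dihydroxy-4'-methoxyacetophenone); 2 (4-(benzyloxy)-3-bromobenzaldehyde)
Product: 5 bromoflavone (2-[4-(benzyloxy)-3-bromophenyl]-5-hydroxy-7-methoxy-4H-chromen-4-one), via 2'-hydroxychalcone 3 (not isolated), via racemic flavanone 4 (not isolated)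
Conditions: pyrrolidine (0.5 equiv), DMSO, 100 °C; then I2 (10 mol %), 140 °C
Reagents that add atoms: none
Why: Domino Claisen–Schmidt condensation (pyrrolidine-mediated) to the chalcone, oxa-Michael closure to the flavanone and I2/DMSO dehydrogenation (α-iodination, HI loss, DMSO re-oxidises HI) give the flavone; the symmetric 2',6'-diol makes ring closure unambiguous and leaves the chelated 5-OH, the benzyl ether and aryl bromide are inert, and no stereocentre remains.

**Step 2**
Reactants: 5 (bromoflavone); 6 (1-[2,4-bis(benzyloxy)-6-hydroxyphenyl]ethan-1-one)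
Product: 7 deoxybenzoin (1-[2,4-bis(benzyloxy)-6-hydroxyphenyl]-2-[2-(benzyloxy)-5-(5-hydroxy-7-methoxy-4-oxo-4H-chromen-2-yl)phenyl]ethan-1-one)
Conditions: Pd2(dba)3 (2.5 mol %), XPhos (6 mol %), NaOtBu (4.5 equiv), 1,4-dioxane, 80 °C; then aq. NH4Cl
Reagents that add atoms: none
Why: Palladium-catalysed ketone α-arylation (Buchwald–Hartwig type): excess base turns both chelated phenols into phenoxides and the methyl ketone into its enolate, which couples with the arylpalladium bromide from 5 to form the CH2–aryl bond, while the ortho-benzyloxy group and the di-ortho-substituted aryl ketone disfavour a second arylation; no stereocentre is formed.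

**Step 3**
Reactants: 7 (deoxybenzoin); 8 (4-(benzyloxy)benzaldehyde)
Product: 10 tetrabenzyl flavanone ((2S,3R)-5,7-bis(benzyloxy)-3-[2-(benzyloxy)-5-(5-hydroxy-7-methoxy-4-oxo-4H-chromen-2-yl)phenyl]-2-[4-(benzyloxy)phenyl]-2,3-dihydro-4H-chromen-4-one), via alpha-aryl chalcone 9 (not isolated)
Conditions: 9-amino-9-deoxy-epi-quinidine or 9-amino-9-deoxy-epi-quinine (20 mol %, the pseudo-enantiomer giving the drawn configuration), PhCO2H (40 mol %), 4 Å molecular sieves, toluene, 45 °C
Reagents that add atoms: none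
Why: Proposed new method: one cinchona primary-amine/benzoate catalyst is meant to run an asymmetric Knoevenagel/oxa-Michael annulation — its NH2 group condenses with 8 to an iminium that the enol of 7 attacks (Mannich step) and then leaves again by β-elimination to give enone 9, after which the quinuclidinium/benzoate pair of the same chiral catalyst deprotonates the chelated ring A phenol while hydrogen-bonding the enone carbonyl, so that the phenoxide adds 6-endo to one face of C-β (C2–O1 bond, C2 = S) and the acidic 3-H of the α-aryl ketone then equilibrates under the amine to the diequatorial trans (3R) isomer faster than the ring can reopen; the closest known reactions are the piperidine-mediated deoxybenzoin/aldehyde annulation to racemic trans-2,3-diarylchroman-4-ones and the cinchona- or thiourea-catalysed enantioselective oxa-Michael cyclisation of 2'-hydroxychalcones and alkylidene β-keto esters, neither of which has been shown for α-aryl enones or coupled to the condensation.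

**Step 4**
Reactants: 10 (tetrabenzyl flavanone)
Product: 11 target ((2S,3R)-5,7-dihydroxy-3-[2-hydroxy-5-(5-hydroxy-7-methoxy-4-oxo-4H-chromen-2-yl)phenyl]-2-(4-hydroxyphenyl)-2,3-dihydro-4H-chromen-4-one)
Conditions: H2 (1 atm), 10% Pd/C, THF/MeOH, rt
Reagents that add atoms: none
Why: Hydrogenolysis of the four aryl benzyl ethers over Pd/C is neutral, so neither retro-oxa-Michael racemisation at C2 nor epimerisation at C3 can occur, and the flavone C2=C3 bond, the chelated aryl ketones and the methyl ether are untouched at 1 atm and room temperature.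

**Compound list**
1 | 2',6'-dihydroxy-4'-methoxyacetophenone | CC(=O)c1c(O)cc(OC)cc1O | starting material
2 | 4-(benzyloxy)-3-bromobenzaldehyde | O=Cc1ccc(OCc2ccccc2)c(Br)c1 | starting material
3 | (E)-3-[4-(benzyloxy)-3-bromophenyl]-1-(2,6-dihydroxy-4-methoxyphenyl)prop-2-en-1-one | COc1cc(O)c(C(=O)/C=C/c2ccc(OCc3ccccc3)c(Br)c2)c(O)c1 | intermediate
4 | 2-[4-(benzyloxy)-3-bromophenyl]-5-hydroxy-7-methoxy-2,3-dihydro-4H-chromen-4-one (racemic, C2 undefined) | COc1cc(O)c2c(c1)OC(c1ccc(OCc3ccccc3)c(Br)c1)CC2=O | intermediate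
5 | 2-[4-(benzyloxy)-3-bromophenyl]-5-hydroxy-7-methoxy-4H-chromen-4-one | COc1cc(O)c2c(=O)cc(-c3ccc(OCc4ccccc4)c(Br)c3)oc2c1 | intermediate
6 | 1-[2,4-bis(benzyloxy)-6-hydroxyphenyl]ethan-1-one | CC(=O)c1c(O)cc(OCc2ccccc2)cc1OCc1ccccc1 | starting material
7 | 1-[2,4-bis(benzyloxy)-6-hydroxyphenyl]-2-[2-(benzyloxy)-5-(5-hydroxy-7-methoxy-4-oxo-4H-chromen-2-yl)phenyl]ethan-1-one | COc1cc(O)c2c(=O)cc(-c3ccc(OCc4ccccc4)c(CC(=O)c4c(O)cc(OCc5ccccc5)cc4OCc4ccccc4)c3)oc2c1 | intermediate
8 | 4-(benzyloxy)benzaldehyde | O=Cc1ccc(OCc2ccccc2)cc1 | starting material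
9 | (E)-1-[2,4-bis(benzyloxy)-6-hydroxyphenyl]-2-[2-(benzyloxy)-5-(5-hydroxy-7-methoxy-4-oxo-4H-chromen-2-yl)phenyl]-3-[4-(benzyloxy)phenyl]prop-2-en-1-one | COc1cc(O)c2c(=O)cc(-c3ccc(OCc4ccccc4)c(/C(C(=O)c4c(O)cc(OCc5ccccc5)cc4OCc4ccccc4)=C\c4ccc(OCc5ccccc5)cc4)c3)oc2c1 | intermediate
10 | (2S,3R)-5,7-bis(benzyloxy)-3-[2-(benzyloxy)-5-(5-hydroxy-7-methoxy-4-oxo-4H-chromen-2-yl)phenyl]-2-[4-(benzyloxy)phenyl]-2,3-dihydro-4H-chromen-4-one | COc1cc(O)c2c(=O)cc(-c3ccc(OCc6ccccc6)c([C@H]4C(=O)c5c(OCc6ccccc6)cc(OCc6ccccc6)cc5O[C@@H]4c4ccc(OCc6ccccc6)cc4)c3)oc2c1 | intermediate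
11 | (2S,3R)-5,7-dihydroxy-3-[2-hydroxy-5-(5-hydroxy-7-methoxy-4-oxo-4H-chromen-2-yl)phenyl]-2-(4-hydroxyphenyl)-2,3-dihydro-4H-chromen-4-one | COc1cc(O)c2c(=O)cc(-c3ccc(O)c([C@H]4C(=O)c5c(O)cc(O)cc5O[C@@H]4c4ccc(O)cc4)c3)oc2c1 | target

**Totals**
Total step count: 4. Longest linear sequence: 4 (steps 1 to 4; compounds 6 and 8 enter as bought materials).

**Three steps most likely to fail**

Step 3 (the proposed new annulation). The condensation may be slow at 45 °C with an electron-rich aldehyde and a hindered ketone, the enantioselectivity is untested, and prolonged exposure could erode it through ring opening. The pseudo-enantiomer of the catalyst that leads to 10 is identified by a test reaction. Fallback with known chemistry: setting out from 7 (with 8), piperidine in EtOH at reflux effects the established racemic annulation and gives the trans racemate. This is a 1:1 mixture of 10 and its mirror image, the (2R,3S)-tetrabenzyl flavanone F1. Preparative chiral SFC on an amylose carbamate phase separates them and the route is rejoined at 10. F1 can be racemised with piperidine by way of ring opening to 9 and recycled.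

Step 2 (α-arylation in the presence of two free, chelated phenols). The phenoxide-bearing ketone may enolise poorly, or the flavone may suffer under the strong base. Fallback: setting out from 5, decarboxylative cyanomethylation (NCCH2CO2K, Pd2(dba)3, XPhos, mesitylene, 140 °C) gives the arylacetonitrile F2. Houben–Hoesch acylation of phloroglucinol with F2 (ZnCl2, HCl gas, Et2O/1,4-dioxane, 0 °C; then hot water) gives the 2,4,6-trihydroxydeoxybenzoin F3. Benzyl bromide (2.1 equiv) with K2CO3 in DMF then benzylates the 4-OH and one of the two equivalent ortho-OH groups of ring A. The remaining ortho-OH and the flavone 5-OH stay chelated, and the route is rejoined at 7.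

Step 1 (one-pot flavone synthesis from a 2',6'-dihydroxyacetophenone). The doubly chelated ketone may condense sluggishly and give a mixture. Fallback: setting out from 2, Pinnick oxidation (NaClO2, NaH2PO4, 2-methyl-2-butene, tBuOH/H2O) gives 4-(benzyloxy)-3-bromobenzoic acid F4. SOCl2 (cat. DMF, toluene, 70 °C) converts it into 4-(benzyloxy)-3-bromobenzoyl chloride F5. The trilithium salt of 1 (LiN(SiMe3)2, 4 equiv, THF, −78 °C) is C-acylated by F5 to the 1,3-diketone F6, the Baker–Venkataraman-type intermediate. Cyclodehydration (cat. H2SO4, AcOH, 60 °C) closes the pyranone and rejoins the route at 5.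

**Further compounds**
F1 | step 3 | (2R,3S)-5,7-bis(benzyloxy)-3-[2-(benzyloxy)-5-(5-hydroxy-7-methoxy-4-oxo-4H-chromen-2-yl)phenyl]-2-[4-(benzyloxy)phenyl]-2,3-dihydro-4H-chromen-4-one | COc1cc(O)c2c(=O)cc(-c3ccc(OCc6ccccc6)c([C@@H]4C(=O)c5c(OCc6ccccc6)cc(OCc6ccccc6)cc5O[C@H]4c4ccc(OCc6ccccc6)cc4)c3)oc2c1
F2 | step 2 | 2-[2-(benzyloxy)-5-(5-hydroxy-7-methoxy-4-oxo-4H-chromen-2-yl)phenyl]acetonitrile | COc1cc(O)c2c(=O)cc(-c3ccc(OCc4ccccc4)c(CC#N)c3)oc2c1
F3 | step 2 | 2-[2-(benzyloxy)-5-(5-hydroxy-7-methoxy-4-oxo-4H-chromen-2-yl)phenyl]-1-(2,4,6-trihydroxyphenyl)ethan-1-one | COc1cc(O)c2c(=O)cc(-c3ccc(OCc4ccccc4)c(CC(=O)c4c(O)cc(O)cc4O)c3)oc2c1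
F4 | step 1 | 4-(benzyloxy)-3-bromobenzoic acid | O=C(O)c1ccc(OCc2ccccc2)c(Br)c1
F5 | step 1 | 4-(benzyloxy)-3-bromobenzoyl chloride | O=C(Cl)c1ccc(OCc2ccccc2)c(Br)c1
F6 | step 1 | 1-[4-(benzyloxy)-3-bromophenyl]-3-(2,6-dihydroxy-4-methoxyphenyl)propane-1,3-dione | COc1cc(O)c(C(=O)CC(=O)c2ccc(OCc3ccccc3)c(Br)c2)c(O)c1
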